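**Retrosynthetic overview**
1. Ring labels: A is the ring with OH para to its diaryl ether oxygen (hydroquinone type), B the para-phenylene, C the ring with OH ortho to its diaryl ether oxygen (catechol type), D the meta-phenylene. The plan rests on the CH2–CH2 bridge joining the ring C carbon para to OH with the ring D carbon meta to the ether oxygen. Its two carbons are equivalent and each is bonded to an sp2 aryl carbon, so the bridge can be cut out as one symmetrical C2 piece.
2. With the bridge adjusted to an (E)-CH=CH unit and both phenols masked as methyl ethers, both aryl–CH bonds are cut at once. This gives an open-chain diiodide (iodine on rings C and D) and (E)-1,2-bis(tributylstannyl)ethene, joined by a twofold Stille coupling.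
3. The diiodide is cut at the A–B ethano bridge: Wittig olefination of a B–C aldehyde with an A–D benzylic ylide, then diimide reduction, which spares the C–I bonds.
4. Each half is cut at its diaryl ether C–O bond by SNAr of a phenol on a fluorobenzaldehyde. The ring C iodine is added afterwards, and the ring D iodine is bought in.
5. Ring order: the four benzene rings are purchased. The 18-membered macrocycle is the only ring made (step 8), and hydrogenation and BBr3 demethylation finish the target.

Key step: step 8

Remark: the target has no stereocentre. The Wittig stilbene is carried forward as its E/Z mixture and drawn without geometry, because the next step saturates it.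

Step 1
Reactants: 1 guaiacol (2-methoxyphenol); 2 4-fluorobenzaldehyde
Product: 3 4-(2-methoxyphenoxy)benzaldehyde
Conditions: K2CO3, DMF, 120 °C
Reagents that add atoms: none
Why: Nucleophilic aromatic substitution (SNAr), in which the para-formyl group stabilises the Meisenheimer adduct so that the phenoxide of 1 should displace fluoride from 2 without a metal catalyst.

Step 2
Reactants: 3 4-(2-methoxyphenoxy)benzaldehyde
Product: 4 4-(5-iodo-2-methoxyphenoxy)benzaldehyde
Conditions: NIS, TFA (cat.), MeCN, rt, dark
Reagents that add atoms: N-iodosuccinimide, O=C1CCC(=O)N1I
Why: Electrophilic aromatic iodination, in which ring B is deactivated by its formyl group and on ring C the methoxy oxygen is the stronger donor because the ether oxygen shares its lone pair with the formylphenyl ring, so iodine should enter at the open position para to OMe, the carbon that carries the C–D bridge in the target.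

Step 3
Reactants: 5 3-iodophenol; 6 2-fluoro-5-methoxybenzaldehyde
Product: 7 2-(3-iodophenoxy)-5-methoxybenzaldehyde
Conditions: K2CO3, DMA, 150 °C
Reagents that add atoms: none
Why: SNAr, in which the ortho-formyl group activates the C–F bond of 6 enough to offset the para-methoxy donor at this temperature, while the C–I bond of 5 stays inert because no copper or palladium is present.

Step 4
Reactants: 7 2-(3-iodophenoxy)-5-methoxybenzaldehyde
Product: 8 [2-(3-iodophenoxy)-5-methoxyphenyl]methanol
Conditions: NaBH4, MeOH/THF, 0 °C
Reagents that add atoms: none
Why: Borohydride reduction of an aryl aldehyde, which leaves the aryl iodide and both kinds of ether untouched.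

Step 5
Reactants: 8 [2-(3-iodophenoxy)-5-methoxyphenyl]methanol
Product: 9 {[2-(3-iodophenoxy)-5-methoxyphenyl]methyl}triphenylphosphonium bromide
Conditions: PPh3·HBr, MeCN, reflux
Reagents that add atoms: triphenylphosphine hydrobromide, [Br-].c1ccc(cc1)[PH+](c1ccccc1)c1ccccc1
Why: Direct phosphonium salt formation from a benzylic alcohol, in which the HBr carried by the reagent turns hydroxyl into water as leaving group and PPh3 takes the benzylic carbon by nucleophilic substitution, saving a separate bromination.

Step 6
Reactants: 9 {[2-(3-iodophenoxy)-5-methoxyphenyl]methyl}triphenylphosphonium bromide; 4 4-(5-iodo-2-methoxyphenoxy)benzaldehyde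
Product: 11 1-[2-(3-iodophenoxy)-5-methoxyphenyl]-2-[4-(5-iodo-2-methoxyphenoxy)phenyl]ethene (E/Z mixture), via benzylic ylide 10 (not isolated)
Conditions: KOtBu, THF, 0 °C; then 4, 0 °C to rt
Reagents that add atoms: none
Why: Wittig olefination, in which deprotonation of 9 gives the semistabilised ylide 10 that adds to aldehyde 4 and collapses to the stilbene and triphenylphosphine oxide, an alkoxide base being chosen over an alkyllithium so that neither C–I bond suffers halogen–metal exchange.

Step 7
Reactants: 11 1-[2-(3-iodophenoxy)-5-methoxyphenyl]-2-[4-(5-iodo-2-methoxyphenoxy)phenyl]ethene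
Product: 12 open-chain diiodide 1-[2-(3-iodophenoxy)-5-methoxyphenyl]-2-[4-(5-iodo-2-methoxyphenoxy)phenyl]ethane
Conditions: TsNHNH2, NaOAc (buffer), DME/H2O, reflux
Reagents that add atoms: none
Why: Diimide reduction, in which HN=NH released from the sulfonyl hydrazide delivers two hydrogens to the C=C bond through a concerted cyclic transition state and does not touch the C–I bonds that hydrogenation over palladium would cleave.

Step 8
Reactants: 12 open-chain diiodide 1-[2-(3-iodophenoxy)-5-methoxyphenyl]-2-[4-(5-iodo-2-methoxyphenoxy)phenyl]ethane; 13 (E)-1,2-bis(tributylstannyl)ethene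
Product: 16 macrocyclic (E)-stilbene dimethyl ether (18-membered ring; one trans CH=CH unit joins the ring C carbon para to OMe to the ring D carbon meta to O), via ring D vinylstannane 14 (not isolated), via ring C vinylstannane 15 (not isolated)
Conditions: Pd2(dba)3 (10 mol %), AsPh3 (40 mol %), iPr2NEt, degassed DMF, 60 °C; equimolar 12 and 13 in THF co-added by syringe pump over 24 h (final about 1 mM); chromatography on K2CO3-loaded silica
Reagents that add atoms: none
Why: Twofold Stille cross-coupling in one flask: zerovalent palladium, formed from Pd2(dba)3 and the weakly bound ligand AsPh3, inserts into one C–I bond of 12 (the less electron-rich ring D iodide should go first and give 14, while entry at ring C gives 15 and leads to the same product), one tin end of 13 transmetalates to the divalent arylpalladium iodide, and reductive elimination forms the first aryl–CH bond. Oxidative addition at the remaining C–I bond then places arylpalladium and vinyltin termini in the same molecule, and intramolecular transmetalation to a large palladacycle followed by reductive elimination forms the second aryl–CH bond and closes the 18-membered ring, that is, an end-to-end macrocyclisation by C(sp2)–C(sp2) coupling. The closest known chemistry is the stitching macrocyclisation of diiodides with 1,2-bis(stannyl)ethenes, together with the twofold coupling of aryl iodides with 13 that is routinely used for symmetrical stilbenes and arylene–vinylene chains. No stereocentre is created, and the trans geometry of 13 should be carried into 16 because transmetalation and reductive elimination both proceed with retention at the alkene carbons. Since 13 has two identical ends it cannot be built in the wrong way round and the order in which the iodides react is irrelevant, so the one contest to be won is cyclisation against chain growth, which is addressed by feeding equimolar 12 and 13 slowly into the catalyst so that neither partner accumulates. The substrate helps through its flexible A–B CH2–CH2 link and its two ether oxygens, which act as hinges and let the meta-substituted carbons of rings C and D reach across the rigid trans C2 unit.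

Step 9
Reactants: 16 macrocyclic (E)-stilbene dimethyl ether
Product: 17 macrocyclic bis(bibenzyl) dimethyl ether (both bridges CH2–CH2)
Conditions: H2 (1 atm), 10% Pd/C, EtOAc/MeOH, rt
Reagents that add atoms: none
Why: Heterogeneous catalytic hydrogenation, for which the disubstituted stilbene C=C is the only reducible group left, since no halogen remains and neither the diaryl nor the methyl ethers contain a benzylic C–O bond.

Step 10
Reactants: 17 macrocyclic bis(bibenzyl) dimethyl ether
Product: 19 target macrocyclic bis(bibenzyl) diphenol CNP0135015.0, via bis(dibromoboryl) ether 18 (not isolated)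
Conditions: BBr3 (excess), CH2Cl2, −78 °C to rt; then ice-water
Reagents that add atoms: none
Why: Lewis-acid cleavage of aryl methyl ethers with BBr3, in which boron binds each methoxy oxygen and bromide attacks the methyl carbon by SN2 to give aryloxyborane 18 that is hydrolysed on work-up, whereas the diaryl ether oxygens offer no sp3 carbon for attack and stay intact.

**Compound list**
1 | guaiacol (2-methoxyphenol) | COc1ccccc1O | starting material
2 | 4-fluorobenzaldehyde | O=Cc1ccc(F)cc1 | starting material
3 | 4-(2-methoxyphenoxy)benzaldehyde | COc1ccccc1Oc1ccc(C=O)cc1 | intermediate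
4 | 4-(5-iodo-2-methoxyphenoxy)benzaldehyde | COc1ccc(I)cc1Oc1ccc(C=O)cc1 | intermediate
5 | 3-iodophenol | Oc1cccc(I)c1 | starting material
6 | 2-fluoro-5-methoxybenzaldehyde | COc1ccc(F)c(C=O)c1 | starting material
7 | 2-(3-iodophenoxy)-5-methoxybenzaldehyde | COc1ccc(Oc2cccc(I)c2)c(C=O)c1 | intermediate
8 | [2-(3-iodophenoxy)-5-methoxyphenyl]methanol | COc1ccc(Oc2cccc(I)c2)c(CO)c1 | intermediate
9 | {[2-(3-iodophenoxy)-5-methoxyphenyl]methyl}triphenylphosphonium bromide | COc1ccc(Oc2cccc(I)c2)c(C[P+](c2ccccc2)(c2ccccc2)c2ccccc2)c1.[Br-] | intermediate
10 | benzylic ylide, [2-(3-iodophenoxy)-5-methoxybenzylidene]triphenylphosphorane | COc1ccc(Oc2cccc(I)c2)c(C=P(c2ccccc2)(c2ccccc2)c2ccccc2)c1 | intermediate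
11 | 1-[2-(3-iodophenoxy)-5-methoxyphenyl]-2-[4-(5-iodo-2-methoxyphenoxy)phenyl]ethene (E/Z mixture) | COc1ccc(Oc2cccc(I)c2)c(c1)C=Cc1ccc(cc1)Oc1cc(I)ccc1OC | intermediate
12 | open-chain diiodide, 1-[2-(3-iodophenoxy)-5-methoxyphenyl]-2-[4-(5-iodo-2-methoxyphenoxy)phenyl]ethane | COc1ccc(Oc2cccc(I)c2)c(c1)CCc1ccc(cc1)Oc1cc(I)ccc1OC | intermediate
13 | (E)-1,2-bis(tributylstannyl)ethene | CCCC[Sn](CCCC)(CCCC)/C=C/[Sn](CCCC)(CCCC)CCCC | starting material
14 | ring D vinylstannane (12 with the ring D iodine replaced by (E)-2-(tributylstannyl)ethenyl) | COc1ccc(Oc2cccc(/C=C/[Sn](CCCC)(CCCC)CCCC)c2)c(c1)CCc1ccc(cc1)Oc1cc(I)ccc1OC | intermediate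
15 | ring C vinylstannane (12 with the ring C iodine replaced by (E)-2-(tributylstannyl)ethenyl) | COc1ccc(Oc2cccc(I)c2)c(c1)CCc1ccc(cc1)Oc1cc(/C=C/[Sn](CCCC)(CCCC)CCCC)ccc1OC | intermediate
16 | macrocyclic (E)-stilbene dimethyl ether | COc1ccc2c(c1)CCc1ccc(cc1)Oc1cc(ccc1OC)/C=C/c1cccc(c1)O2 | intermediate
17 | macrocyclic bis(bibenzyl) dimethyl ether | COc1ccc2c(c1)CCc1ccc(cc1)Oc1cc(ccc1OC)CCc1cccc(c1)O2 | intermediate
18 | bis(dibromoboryl) ether of the target | BrB(Br)Oc1ccc2c(c1)CCc1ccc(cc1)Oc1cc(ccc1OB(Br)Br)CCc1cccc(c1)O2 | intermediate
19 | target macrocyclic bis(bibenzyl) diphenol CNP0135015.0 | Oc1ccc2c(c1)CCc1ccc(cc1)Oc1cc(ccc1O)CCc1cccc(c1)O2 | target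

**Totals**
Total step count: 10. Longest linear sequence: 8 steps (steps 3, 4, 5, 6, 7, 8, 9, 10, starting from 5 and 6).

**Three steps most likely to fail**

**Step 8.**
- Risk: chain growth may outrun ring closure. The vinyltin terminus may be lost by protodestannylation during the long addition. The second transmetalation may stall because the chain has to fold around a rigid trans unit.
- Fallback: it sets out from 12 and separates carbon delivery from ring closure.
- Twofold Stille coupling of 12 with tributyl(vinyl)stannane (Pd(PPh3)4, toluene, 100 °C, ordinary concentration) should give the divinyl compound 1-[2-(3-ethenylphenoxy)-5-methoxyphenyl]-2-[4-(5-ethenyl-2-methoxyphenoxy)phenyl]ethane F1.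
- Ring-closing metathesis of its two styrene ends (second-generation Grubbs catalyst, CH2Cl2, reflux, about 1 mM, ethene swept out) then forms the C=C bond itself. It should give 16, possibly together with the macrocyclic (Z)-stilbene dimethyl ether F2.
- Both isomers are saturated under the conditions of step 9, so the fallback comes back to the route at 17.

**Step 3.**
- Risk: displacement of fluoride may be sluggish because the para-methoxy group feeds electron density to the carbon under attack, and the aldehyde may degrade at the temperature needed.
- Fallback: it sets out from 5 and reverses the polarity at ring A.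
- Chan–Lam coupling of 5 with purchased (2-formyl-4-methoxyphenyl)boronic acid (Cu(OAc)2, pyridine, 4 Å molecular sieves, CH2Cl2, air, rt) forms the same C–O bond oxidatively at room temperature. Under these conditions the aryl iodide is inert and the methoxy donor is no handicap.
- It comes back to the route at 7 and makes no compound outside the list (F0).

**Step 2.**
- Risk: positional selectivity may be poor (competing attack para to the aryloxy oxygen), or over-iodination may occur, giving isomers that are hard to separate at this stage.
- Fallback: it sets out from 1 and installs iodine before the ether is made, under a stronger electronic bias.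
- Acetylation (Ac2O, pyridine) gives 2-methoxyphenyl acetate F3.
- Iodination with ICl in CH2Cl2 goes para to OMe because acetoxy is a much weaker donor, and gives 5-iodo-2-methoxyphenyl acetate F4.
- Methanolysis (K2CO3 cat., MeOH) gives 5-iodo-2-methoxyphenol F5.
- SNAr of F5 on 2 under the conditions of step 1 comes back to the route at 4.

**Further compounds**
F1 | step 8 | 1-[2-(3-ethenylphenoxy)-5-methoxyphenyl]-2-[4-(5-ethenyl-2-methoxyphenoxy)phenyl]ethane | COc1ccc(Oc2cccc(C=C)c2)c(c1)CCc1ccc(cc1)Oc1cc(C=C)ccc1OC
F2 | step 8 | macrocyclic (Z)-stilbene dimethyl ether | COc1ccc2c(c1)CCc1ccc(cc1)Oc1cc(ccc1OC)/C=C\c1cccc(c1)O2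
F0 | step 3 | none | none
F3 | step 2 | 2-methoxyphenyl acetate | COc1ccccc1OC(C)=O
F4 | step 2 | 5-iodo-2-methoxyphenyl acetate | COc1ccc(I)cc1OC(C)=O
F5 | step 2 | 5-iodo-2-methoxyphenol | COc1ccc(I)cc1O
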